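**Retrosynthetic overview**
- Last, ring B (the γ-lactone, O6–C12) is closed from a C12 acid once O6 is unmasked; before that, O8 is acylated with a protected (Z)-2-(hydroxymethyl)but-2-enoic acid.
- Ring A (the cyclohexane) is opened at C5–C10 and C7–C8, giving an acyclic 3-hydroxy-1,5-diene (C10=C9–C8(OH)–C3–C4=C5) that carries an allylsilane on C7=C11. An anionic oxy-Cope shift makes C5–C10 and releases the C8 aldehyde, and the allylsilane carbon C7 closes onto it in the same flask.
- Enabling feature: in ring A both C5 and C7 carry a prop-1-en-2-yl-type unit (C4=C3H2, C11=C13H2), and C8 is an oxygenated carbon two atoms from the vinyl-bearing quaternary C10. Each new ring bond is therefore an allyl-transposition bond (a [3,3] bond and an SE2′ bond).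
- The rearrangement precursor comes from alkyne chemistry: (E)-dienal + allenylboronate (sets C8), acetylide + Weinreb amide then ketone reduction (sets C6), hydroalumination/iodination/Stille for the Z C4=C5 bond. O6 and O15 are tied in a temporary seven-membered silylene ring that steers the facial selectivity.
- Ring order: temporary dioxasilepine ring, then ring A (key step), then ring B; the silylene ring is removed in the last step.

Key step: step 14

Remark: locants follow the usual elemanolide numbering: C10 quaternary carbon (C1=C2 vinyl, C14 hydroxymethyl), C9 ring CH2, C8 acyloxy carbon, C7 carbon bearing C11 (C12 carbonyl, C13 methylene), C6 lactone carbinol, C5 carbon bearing C4 (C3 methylene, C15 hydroxymethyl).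
Remark: compound 1 is taken as purchasable; otherwise it is one silylation away from but-2-yne-1,4-diol.

Step 1
Reactants: 1 4-[(tert-butyldimethylsilyl)oxy]but-2-yn-1-ol
Product: 2 (2Z)-4-[(tert-butyldimethylsilyl)oxy]-3-iodobut-2-en-1-ol
Conditions: NaAlH2(OCH2CH2OCH3)2, THF, 0 °C; then I2, −78 to 0 °C
Reagents that add atoms: iodine, [I][I]
Why: Hydroxyl-directed trans-hydroalumination of a propargylic alcohol places aluminium on the distal alkyne carbon within a five-membered alkoxyaluminate, and iodinolysis with retention should give the alkenyl iodide with iodine cis to CH2OH, which fixes the later C9=C10 geometry.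

Step 2
Reactants: 2 (2Z)-4-[(tert-butyldimethylsilyl)oxy]-3-iodobut-2-en-1-ol; 3 tributyl(vinyl)stannane
Product: 4 (2E)-3-{[(tert-butyldimethylsilyl)oxy]methyl}penta-2,4-dien-1-ol (vinyl cis to CH2OH)
Conditions: Pd(PPh3)4 (5 mol %), CuI (10 mol %), DMF, 40 °C
Reagents that add atoms: none
Why: Stille cross-coupling of alkenyl iodides with zerovalent palladium proceeds with retention of alkene geometry, so the vinyl group (C1, C2) should end cis to the carbinol arm, as the chair of the later [3,3] shift requires.

Step 3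
Reactants: 4 (2E)-3-{[(tert-butyldimethylsilyl)oxy]methyl}penta-2,4-dien-1-ol
Product: 5 (2E)-3-{[(tert-butyldimethylsilyl)oxy]methyl}penta-2,4-dienal (vinyl cis to CHO)
Conditions: MnO2, CH2Cl2, rt
Reagents that add atoms: none
Why: MnO2 oxidises primary allylic alcohols to enals under neutral heterogeneous conditions (allylic oxidation) without over-oxidation or isomerisation of the trisubstituted alkene.

Step 4
Reactants: 5 (2E)-3-{[(tert-butyldimethylsilyl)oxy]methyl}penta-2,4-dienal; 6 allenylboronic acid pinacol ester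
Product: 7 (4S,5E)-6-{[(tert-butyldimethylsilyl)oxy]methyl}octa-5,7-dien-1-yn-4-ol
Conditions: TRIP phosphoric acid (10 mol %, the enantiomer that delivers the 4S alcohol), 4 Å MS, toluene, −20 °C; aqueous work-up
Reagents that add atoms: none
Why: Brønsted acid-catalysed propargylation of aldehydes with allenylboronates runs through a closed six-membered SE2′ transition state (1,2-addition, propargyl and not allenyl product) in which the chiral phosphate differentiates the aldehyde faces and should set C8 as S.

Step 5
Reactants: 8 prop-2-yn-1-ol; 9 [(trimethylsilyl)methyl]magnesium chloride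
Product: 10 (2E)-3-iodo-2-[(trimethylsilyl)methyl]prop-2-en-1-ol (iodine cis to CH2OH)
Conditions: CuI (10 mol %), THF, 0 °C to rt; then I2, −78 °C
Reagents that add atoms: iodine, [I][I]
Why: Copper-catalysed anti-carbomagnesiation of the propargylic alkoxide delivers the CH2SiMe3 group to the internal carbon and leaves a chelated alkenylmagnesium at the terminus, so that iodinolysis with retention should give the iodide cis to CH2OH and hence the C7=C11 geometry with the silylmethyl arm trans to the later C6.

Step 6
Reactants: 10 (2E)-3-iodo-2-[(trimethylsilyl)methyl]prop-2-en-1-ol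
Product: 11 4-methoxybenzyl ether of 10
Conditions: NaH, 4-methoxybenzyl chloride, Bu4NI (cat.), THF/DMF, 0 °C to rt
Reagents that add atoms: 4-methoxybenzyl chloride, COc1ccc(CCl)cc1
Why: Williamson etherification puts on O12 a 4-methoxybenzyl group that withstands organolithium, hydride, base and Lewis acid steps and can later be removed oxidatively beside silyl ethers.

Step 7
Reactants: 11 4-methoxybenzyl ether of 10; 12 N-methoxy-N-methylcarbamoyl chloride
Product: 13 (2E)-N-methoxy-4-[(4-methoxybenzyl)oxy]-N-methyl-3-[(trimethylsilyl)methyl]but-2-enamide (carbonyl cis to CH2OPMB)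
Conditions: t-BuLi (2.1 equiv), Et2O, −78 °C; then 12, −78 to 0 °C
Reagents that add atoms: none
Why: Iodine–lithium exchange gives the alkenyllithium with retention, and its acylation by the carbamoyl chloride stops at the Weinreb amide, which brings in C6 at the ketone oxidation level.

Step 8
Reactants: 7 (4S,5E)-6-{[(tert-butyldimethylsilyl)oxy]methyl}octa-5,7-dien-1-yn-4-ol; 13 Weinreb amide
Product: 14 (2E,8S,9E)-10-{[(tert-butyldimethylsilyl)oxy]methyl}-1-[(4-methoxybenzyl)oxy]-8-[(triethylsilyl)oxy]-2-[(trimethylsilyl)methyl]dodeca-2,9,11-trien-5-yn-4-one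
Conditions: n-BuLi (1.0 equiv), THF, −78 °C, Et3SiCl, to 0 °C; then n-BuLi (1.05 equiv), −78 °C, then 13, to −20 °C; aq NH4Cl
Reagents that add atoms: chlorotriethylsilane, CC[Si](Cl)(CC)CC
Why: After in-flask silylation of the C8 alkoxide, the lithium acetylide adds once to the Weinreb amide through a stable chelated tetrahedral intermediate (Weinreb ketone synthesis), so the ynone should form without over-addition and without change at C8 or at the alkenes.

Step 9
Reactants: 14 ynone
Product: 15 (2E,4S,8S,9E)-10-{[(tert-butyldimethylsilyl)oxy]methyl}-1-[(4-methoxybenzyl)oxy]-8-[(triethylsilyl)oxy]-2-[(trimethylsilyl)methyl]dodeca-2,9,11-trien-5-yn-4-ol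
Conditions: Ru[(S,S)-TsNCH(Ph)CH(Ph)NH](p-cymene) (2 mol %), i-PrOH, rt (the catalyst enantiomer that gives S propargylic alcohols from alkynyl methyl ketones)
Reagents that add atoms: none
Why: Noyori asymmetric transfer hydrogenation is chemoselective for the carbonyl group of alkynyl ketones and should set the propargylic carbinol C6 (S) by catalyst control, the alkyne taking the place it takes in alkynyl alkyl ketones.

Step 10
Reactants: 15 propargylic alcohol
Product: 16 (2E,4S,5Z,8S,9E)-10-{[(tert-butyldimethylsilyl)oxy]methyl}-6-iodo-1-[(4-methoxybenzyl)oxy]-8-[(triethylsilyl)oxy]-2-[(trimethylsilyl)methyl]dodeca-2,5,9,11-tetraen-4-ol (iodine on C4, cis to C6)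
Conditions: NaAlH2(OCH2CH2OCH3)2, THF, 0 °C; then N-iodosuccinimide, −78 °C
Reagents that add atoms: N-iodosuccinimide, O=C1CCC(=O)N1I
Why: With O8 silylated, only the C6 hydroxyl directs the trans-hydroalumination, which places aluminium on C4 in a five-membered aluminate, and cold iodinolysis with retention should give the iodide cis to C6 faster than the allylsilane is attacked.

Step 11
Reactants: 16 alkenyl iodide; 17 (tributylstannyl)methanol
Product: 18 (2E,4R,5Z,8S,9E)-10-{[(tert-butyldimethylsilyl)oxy]methyl}-6-(hydroxymethyl)-1-[(4-methoxybenzyl)oxy]-8-[(triethylsilyl)oxy]-2-[(trimethylsilyl)methyl]dodeca-2,5,9,11-tetraen-4-ol (same spatial arrangement at C6 as in 16; the descriptor changes by priority only)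
Conditions: Pd(PPh3)4 (10 mol %), 1,4-dioxane, 80 °C
Reagents that add atoms: none
Why: Stille coupling with the hydroxymethylstannane replaces iodine by CH2OH (C15) with retention, so that O15 and O6 come to lie cis across the C4=C5 bond.

Step 12
Reactants: 18 diol
Product: 19 O6,O15-di-tert-butylsilylene of 18 (2,2-di-tert-butyl-4,7-dihydro-1,3,2-dioxasilepine ring holding C15, C4=C5 and C6; C8 triethylsilyl ether)
Conditions: tBu2Si(OTf)2, 2,6-lutidine, CH2Cl2, −40 to 0 °C
Reagents that add atoms: di-tert-butylsilyl bis(trifluoromethanesulfonate), CC(C)(C)[Si](OS(=O)(=O)C(F)(F)F)(OS(=O)(=O)C(F)(F)F)C(C)(C)C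
Why: The cis-2-ene-1,4-diol is the only diol in the molecule and should close readily to the seven-membered di-tert-butylsilylene, a base- and Lewis acid-stable temporary ring that holds the C6–O bond near the plane of the C4=C5 bond.

Step 13
Reactants: 19 silylene triethylsilyl ether
Product: 20 (2S,3E)-1-{(7R)-2,2-di-tert-butyl-7-[(1E)-3-[(4-methoxybenzyl)oxy]-2-[(trimethylsilyl)methyl]prop-1-en-1-yl]-4,7-dihydro-1,3,2-dioxasilepin-5-yl}-4-{[(tert-butyldimethylsilyl)oxy]methyl}hexa-3,5-dien-2-ol
Conditions: PPTS (cat.), MeOH/CH2Cl2, 0 °C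
Reagents that add atoms: none
Why: Acid-catalysed methanolysis cleaves a secondary triethylsilyl ether much faster than the primary tert-butyldimethylsilyl ether or the hindered silylene, which frees only the C8 hydroxyl.

Step 14
Reactants: 20 3-hydroxy-1,5-diene (C8 S; silylene ring; allylsilane)
Product: 22 silylene-protected all-trans cyclohexanol (ring A; free C8 hydroxyl), via aldehyde 21 (not isolated)
Conditions: KH, 18-crown-6, THF, 0 °C to rt; then AcOH, −78 °C; then BF3·OEt2, CH2Cl2, −78 °C (one flask)
Reagents that add atoms: none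
Why: The potassium alkoxide of the 3-hydroxy-1,5-diene C10=C9–C8(O)–C3–C4=C5 undergoes an anion-accelerated [3,3] shift (anionic oxy-Cope) that forms C5–C10, cleaves C8–C3 and gives the enolate of aldehyde 21; after protonation in the flask, BF3 activates the aldehyde for attack by the γ-carbon C7 of the 2-substituted allylsilane (intramolecular Hosomi–Sakurai, SE2′), which forms C7–C8 and the C11=C13 methylene with loss of the silyl group. The closest known reaction types are acyclic anionic oxy-Cope rearrangements that build quaternary carbons, tandem oxy-Cope/carbonyl-ene sequences and intramolecular allylsilane–aldehyde cyclisations to 2-alkenylcyclohexanols. The first event closes no ring, and the second closes ring A by 6-exo-trig attack on the carbonyl group through a chair-like synclinal transition state. C5 and C10 are set together in the chair of the [3,3] shift: the vinyl group (cis to C8 on C9=C10) is axial, C14 and C6 are equatorial, the S-configured C8 oxido group is equatorial and so avoids the axial vinyl group, and C10 adds to C5 on the face anti to the C7 side chain of C6, whose C–O bond the silylene ring holds near the alkene plane. C7 and C8 are set in the chair closure, in which the silylene-fused C5/C6 substituents and the C11 unit are equatorial and the axial CH2OTBS group on C10 forces the BF3-bound oxygen equatorial, which gives the all-trans C5–C8 array. The step needs the concerted shift instead of fragmentation of the alkoxide, and allylation instead of carbonyl-ene closure of the new C3 methylene onto the aldehyde; the non-stabilised allyl fragment with a crown-separated ion pair favours the former, and the allylsilane is far more nucleophilic than the 1,1-disubstituted alkene.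

Step 15
Reactants: 23 but-2-yn-1-ol; 24 tributylstannane
Product: 25 (2Z)-2-(tributylstannyl)but-2-en-1-ol
Conditions: [Cp*RuCl]4 (1.5 mol %), CH2Cl2, rt
Reagents that add atoms: none
Why: Ruthenium-catalysed trans-hydrostannation of propargylic alcohols delivers tin to the carbon next to the carbinol and hydrogen trans to it, so the methyl group should end cis to tin.

Step 16
Reactants: 25 (2Z)-2-(tributylstannyl)but-2-en-1-ol
Product: 26 tert-butyldimethylsilyl ether of 25
Conditions: TBSCl, imidazole, DMF, rt
Reagents that add atoms: tert-butyldimethylsilyl chloride, CC(C)(C)[Si](C)(C)Cl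
Why: Silylation of the primary hydroxyl (standard protection) prevents self-acylation in the later esterification.

Step 17
Reactants: 26 silyl ether of the alkenylstannane
Product: 27 (2Z)-2-{[(tert-butyldimethylsilyl)oxy]methyl}but-2-enoic acid
Conditions: n-BuLi, THF, −78 °C; then CO2; then aq HCl (pH 3), 0 °C
Reagents that add atoms: carbon dioxide, O=C=O
Why: Tin–lithium exchange and carboxylation both proceed with retention at the alkenyl carbon at low temperature, which should give the acid with methyl cis to the carboxyl group (Z).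

Step 18
Reactants: 22 cyclohexanol; 27 (2Z)-2-{[(tert-butyldimethylsilyl)oxy]methyl}but-2-enoic acid
Product: 28 C8 ester of 22 with acid 27
Conditions: 27, 2,4,6-trichlorobenzoyl chloride, Et3N, toluene, rt; then 22, DMAP, 60 °C
Reagents that add atoms: none
Why: Yamaguchi esterification through the mixed anhydride acylates the only free hydroxyl (equatorial C8–OH) and is a standard way to transfer angelate-type acids without Z to E isomerisation.

Step 19
Reactants: 28 ester
Product: 29 C12 allylic alcohol (4-methoxybenzyl group removed)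
Conditions: DDQ, CH2Cl2/pH 7 buffer, 0 °C
Reagents that add atoms: none
Why: Oxidative cleavage of the 4-methoxybenzyl ether by DDQ frees only O12 and should leave silyl ethers, the silylene, the alkenes and the enoate untouched.

Step 20
Reactants: 29 allylic alcohol
Product: 30 C12 aldehyde (2-substituted acrolein)
Conditions: Dess–Martin periodinane, NaHCO3, CH2Cl2, 0 °C to rt
Reagents that add atoms: none
Why: Dess–Martin oxidation converts the primary allylic alcohol into the 2-substituted acrolein under buffered neutral conditions.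

Step 21
Reactants: 30 aldehyde
Product: 31 C12 acrylic acid
Conditions: NaClO2, NaH2PO4, 2-methylbut-2-ene, t-BuOH/H2O, rt
Reagents that add atoms: sodium chlorite, [Na+].[O-]Cl=O
Why: Pinnick oxidation with a hypochlorite scavenger takes the enal to the acrylic acid without attack on the other alkenes or the silyl groups.

Step 22
Reactants: 31 acid
Product: 33 target CNP0338073.1, via seco acid 32 (not isolated)
Conditions: HF·pyridine, pyridine/THF, 0 °C to rt; then PPTS (cat.), toluene, 40 °C
Reagents that add atoms: none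
Why: Fluoride cleaves the silylene and both silyl ethers, and the freed equatorial C6 hydroxyl, the only one within reach of a five-membered ring, should lactonise onto the C12 acid under acid catalysis to close the trans-fused α-methylene-γ-lactone (ring B) without touching any stereocenter.

**Compound list**
1 | 4-[(tert-butyldimethylsilyl)oxy]but-2-yn-1-ol | OCC#CCO[Si](C)(C)C(C)(C)C | starting material
2 | (2Z)-4-[(tert-butyldimethylsilyl)oxy]-3-iodobut-2-en-1-ol | OC/C=C(\I)CO[Si](C)(C)C(C)(C)C | intermediate
3 | tributyl(vinyl)stannane | C=C[Sn](CCCC)(CCCC)CCCC | starting material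
4 | (2E)-3-{[(tert-butyldimethylsilyl)oxy]methyl}penta-2,4-dien-1-ol (vinyl cis to CH2OH) | OC/C=C(\C=C)CO[Si](C)(C)C(C)(C)C | intermediate
5 | (2E)-3-{[(tert-butyldimethylsilyl)oxy]methyl}penta-2,4-dienal (vinyl cis to CHO) | O=C/C=C(\C=C)CO[Si](C)(C)C(C)(C)C | intermediate
6 | allenylboronic acid pinacol ester | C=C=CB1OC(C)(C)C(C)(C)O1 | starting material
7 | (4S,5E)-6-{[(tert-butyldimethylsilyl)oxy]methyl}octa-5,7-dien-1-yn-4-ol | C=C/C(CO[Si](C)(C)C(C)(C)C)=C\[C@@H](O)CC#C | intermediate
8 | prop-2-yn-1-ol | C#CCO | starting material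
9 | [(trimethylsilyl)methyl]magnesium chloride | C[Si](C)(C)C[Mg]Cl | starting material
10 | (2E)-3-iodo-2-[(trimethylsilyl)methyl]prop-2-en-1-ol (iodine cis to CH2OH) | OC/C(C[Si](C)(C)C)=C\I | intermediate
11 | 1-({[(2E)-3-iodo-2-[(trimethylsilyl)methyl]prop-2-en-1-yl]oxy}methyl)-4-methoxybenzene | COc1ccc(COC/C(C[Si](C)(C)C)=C\I)cc1 | intermediate
12 | N-methoxy-N-methylcarbamoyl chloride | CON(C)C(Cl)=O | starting material
13 | (2E)-N-methoxy-4-[(4-methoxybenzyl)oxy]-N-methyl-3-[(trimethylsilyl)methyl]but-2-enamide (carbonyl cis to CH2OPMB) | CON(C)C(=O)/C=C(/C[Si](C)(C)C)COCc1ccc(OC)cc1 | intermediate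
14 | (2E,8S,9E)-10-{[(tert-butyldimethylsilyl)oxy]methyl}-1-[(4-methoxybenzyl)oxy]-8-[(triethylsilyl)oxy]-2-[(trimethylsilyl)methyl]dodeca-2,9,11-trien-5-yn-4-one | C=C/C(CO[Si](C)(C)C(C)(C)C)=C\[C@@H](O[Si](CC)(CC)CC)CC#CC(=O)/C=C(/C[Si](C)(C)C)COCc1ccc(OC)cc1 | intermediate
15 | (2E,4S,8S,9E)-10-{[(tert-butyldimethylsilyl)oxy]methyl}-1-[(4-methoxybenzyl)oxy]-8-[(triethylsilyl)oxy]-2-[(trimethylsilyl)methyl]dodeca-2,9,11-trien-5-yn-4-ol | C=C/C(CO[Si](C)(C)C(C)(C)C)=C\[C@@H](O[Si](CC)(CC)CC)CC#C[C@@H](O)/C=C(/C[Si](C)(C)C)COCc1ccc(OC)cc1 | intermediate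
16 | (2E,4S,5Z,8S,9E)-10-{[(tert-butyldimethylsilyl)oxy]methyl}-6-iodo-1-[(4-methoxybenzyl)oxy]-8-[(triethylsilyl)oxy]-2-[(trimethylsilyl)methyl]dodeca-2,5,9,11-tetraen-4-ol | C=C/C(CO[Si](C)(C)C(C)(C)C)=C\[C@@H](O[Si](CC)(CC)CC)C/C(I)=C/[C@@H](O)/C=C(/C[Si](C)(C)C)COCc1ccc(OC)cc1 | intermediate
17 | (tributylstannyl)methanol | OC[Sn](CCCC)(CCCC)CCCC | starting material
18 | (2E,4R,5Z,8S,9E)-10-{[(tert-butyldimethylsilyl)oxy]methyl}-6-(hydroxymethyl)-1-[(4-methoxybenzyl)oxy]-8-[(triethylsilyl)oxy]-2-[(trimethylsilyl)methyl]dodeca-2,5,9,11-tetraen-4-ol | C=C/C(CO[Si](C)(C)C(C)(C)C)=C\[C@@H](O[Si](CC)(CC)CC)C/C(CO)=C/[C@@H](O)/C=C(/C[Si](C)(C)C)COCc1ccc(OC)cc1 | intermediate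
19 | O6,O15-di-tert-butylsilylene of 18 (2,2-di-tert-butyl-4,7-dihydro-1,3,2-dioxasilepine; C8 triethylsilyl ether) | C=C/C(CO[Si](C)(C)C(C)(C)C)=C\[C@@H](O[Si](CC)(CC)CC)CC1=C[C@H](/C=C(/C[Si](C)(C)C)COCc2ccc(OC)cc2)O[Si](C(C)(C)C)(C(C)(C)C)OC1 | intermediate
20 | (2S,3E)-1-{(7R)-2,2-di-tert-butyl-7-[(1E)-3-[(4-methoxybenzyl)oxy]-2-[(trimethylsilyl)methyl]prop-1-en-1-yl]-4,7-dihydro-1,3,2-dioxasilepin-5-yl}-4-{[(tert-butyldimethylsilyl)oxy]methyl}hexa-3,5-dien-2-ol | C=C/C(CO[Si](C)(C)C(C)(C)C)=C\[C@@H](O)CC1=C[C@H](/C=C(/C[Si](C)(C)C)COCc2ccc(OC)cc2)O[Si](C(C)(C)C)(C(C)(C)C)OC1 | intermediate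
21 | aldehyde after the [3,3] shift: C8 aldehyde, quaternary C10 (vinyl, CH2OTBS), C5 on the 6-methylene-1,3,2-dioxasilepane ring, C6 bearing the allylsilane side chain (C5, C6 and C10 as in the target) | C=C[C@](CO[Si](C)(C)C(C)(C)C)(CC=O)[C@@H]1C(=C)CO[Si](C(C)(C)C)(C(C)(C)C)O[C@H]1/C=C(/C[Si](C)(C)C)COCc2ccc(OC)cc2 | intermediate (not isolated)
22 | cyclohexanol: ring A with C5, C6, C7, C8 and C10 as in the target; O6/O15 silylene, C14 OTBS, C12 OPMB, free C8 hydroxyl | C=C[C@]1(CO[Si](C)(C)C(C)(C)C)C[C@H](O)[C@@H](C(=C)COCc2ccc(OC)cc2)[C@@H]3O[Si](C(C)(C)C)(C(C)(C)C)OCC(=C)[C@@H]13 | intermediate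
23 | but-2-yn-1-ol | CC#CCO | starting material
24 | tributylstannane | CCCC[SnH](CCCC)CCCC | starting material
25 | (2Z)-2-(tributylstannyl)but-2-en-1-ol | C/C=C(/CO)[Sn](CCCC)(CCCC)CCCC | intermediate
26 | tert-butyl(dimethyl){[(2Z)-2-(tributylstannyl)but-2-en-1-yl]oxy}silane | C/C=C(/CO[Si](C)(C)C(C)(C)C)[Sn](CCCC)(CCCC)CCCC | intermediate
27 | (2Z)-2-{[(tert-butyldimethylsilyl)oxy]methyl}but-2-enoic acid | C/C=C(/CO[Si](C)(C)C(C)(C)C)C(=O)O | intermediate
28 | C8 (2Z)-2-(silyloxymethyl)but-2-enoate of 22 | C=C[C@]1(CO[Si](C)(C)C(C)(C)C)C[C@H](OC(=O)/C(=C\C)CO[Si](C)(C)C(C)(C)C)[C@@H](C(=C)COCc2ccc(OC)cc2)[C@@H]3O[Si](C(C)(C)C)(C(C)(C)C)OCC(=C)[C@@H]13 | intermediate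
29 | C12 allylic alcohol from 28 | C=C[C@]1(CO[Si](C)(C)C(C)(C)C)C[C@H](OC(=O)/C(=C\C)CO[Si](C)(C)C(C)(C)C)[C@@H](C(=C)CO)[C@@H]3O[Si](C(C)(C)C)(C(C)(C)C)OCC(=C)[C@@H]13 | intermediate
30 | C12 aldehyde | C=C[C@]1(CO[Si](C)(C)C(C)(C)C)C[C@H](OC(=O)/C(=C\C)CO[Si](C)(C)C(C)(C)C)[C@@H](C(=C)C=O)[C@@H]3O[Si](C(C)(C)C)(C(C)(C)C)OCC(=C)[C@@H]13 | intermediate
31 | C12 carboxylic acid | C=C[C@]1(CO[Si](C)(C)C(C)(C)C)C[C@H](OC(=O)/C(=C\C)CO[Si](C)(C)C(C)(C)C)[C@@H](C(=C)C(O)=O)[C@@H]3O[Si](C(C)(C)C)(C(C)(C)C)OCC(=C)[C@@H]13 | intermediate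
32 | seco acid (all silyl groups removed; free C6 hydroxyl and C12 acid) | C=C[C@]1(CO)C[C@H](OC(=O)/C(=C\C)CO)[C@@H](C(=C)C(O)=O)[C@H](O)[C@H]1C(=C)CO | intermediate (not isolated)
33 | CNP0338073.1 | C=C[C@]1(CO)C[C@H](OC(=O)/C(=C\C)CO)[C@H]2C(=C)C(=O)O[C@@H]2[C@H]1C(=C)CO | target

**Step count**
Total: 22 steps. Longest linear sequence: 16 steps (steps 1–4, 8–14, 18–22).

**Three steps most likely to fail**

Step 14. In the first stage the alkoxide may fragment by retro-allylation instead of rearranging. In the Lewis acid stage the allylsilane may be protodesilylated, or the new C3 methylene may close onto the aldehyde in a carbonyl-ene reaction. The fallback sets out from 20: the rearrangement is run alone (KH, 18-crown-6) and aldehyde 21 is isolated. The silyl group is then exchanged for bromine with allylic transposition (N-bromosuccinimide, CH2Cl2, −78 °C) to give the allylic bromide F1. The C7–C8 bond is closed by intramolecular Nozaki–Hiyama–Kishi allylation (CrCl2, THF), whose closed chair transition state should give the same trans C7/C8 relation. The sequence comes back to the route at 22.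

Step 9. Hydride delivery may discriminate poorly between the alkynyl and the alkenyl flank of the ketone, or the E enone may isomerise. The fallback replaces ketone reduction by an asymmetric carbon–carbon bond formation and sets out from 13 and 7. Weinreb amide 13 is reduced with DIBAL-H (−78 °C) to the E enal F2. Alkyne 7 is silylated (Et3SiCl, imidazole) to the triethylsilyl ether F3. Me2Zn/ProPhenol-catalysed alkynylation of F2 with F3 (ligand enantiomer that gives the S carbinol) comes back to the route at 15.

Step 10. The iodinating agent may attack the allylsilane (iododesilylation) in competition with the alkenylaluminate. The fallback sets out from 15: after the same hydroalumination the alkenylaluminate is carboxylated with CO2 instead. The Z γ-hydroxy acrylate closes to the butenolide F4, and DIBAL-H reduction of F4 comes back to the route at diol 18, so that 16 and the Stille step are bypassed.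

**Further compounds**
F1 | step 14 | allylic bromide from 21 (bromine on C7, exocyclic C11=C13 methylene; both C7 epimers) | C=C[C@](CO[Si](C)(C)C(C)(C)C)(CC=O)[C@@H]1C(=C)CO[Si](C(C)(C)C)(C(C)(C)C)O[C@H]1C(Br)C(=C)COCc2ccc(OC)cc2
F2 | step 9 | (2E)-4-[(4-methoxybenzyl)oxy]-3-[(trimethylsilyl)methyl]but-2-enal (formyl cis to CH2OPMB) | O=C/C=C(/C[Si](C)(C)C)COCc1ccc(OC)cc1
F3 | step 9 | triethylsilyl ether of 7 | C=C/C(CO[Si](C)(C)C(C)(C)C)=C\[C@@H](O[Si](CC)(CC)CC)CC#C
F4 | step 10 | butenolide from 15 (O6–C15 lactone; C8 triethylsilyl ether) | C=C/C(CO[Si](C)(C)C(C)(C)C)=C\[C@@H](O[Si](CC)(CC)CC)CC1=C[C@H](/C=C(/C[Si](C)(C)C)COCc2ccc(OC)cc2)OC1=O
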